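## Retrosynthetic overview
1. Target 27 is epicatechin-(4β→8)-epicatechin-(4β→6)-epicatechin. Cut both interflavan bonds (flavan-4-yl cation plus ring A arene); all three units come from one monomer, tetra-O-benzylepicatechin 21.
2. Br at C8 caps the top unit and blocks C8 of the bottom unit, so only C6 is open. Bonds are made top-down: 4β→8, then C4 oxidation of the middle unit, then 4β→6. One hydrogenolysis removes 12 Bn and 2 Br.
3. 21 comes from rac-flavan-3-one 20 by dynamic kinetic resolution hydrogenation, which sets 2R and 3R together.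
4. 20 comes from the isoflavan-type lactol 18 by a cationic 1,2-aryl shift C3→C2 (key step).
5. 18 comes from an o-quinone methide (resorcinol, CH2O) plus a mandelate enediolate (catechol, glyoxylic acid). Rings A and B are bought as arenes; ring C is closed in step 7 and re-shaped in step 8.

Assumption: 11 to 20 are racemates (18 and 19 are also anomer mixtures) and are written without stereo labels; absolute configuration enters in step 9.

## Route

**Step 1**
Reactants: 1 resorcinol
Product: 4 5-(4,4,5,5-tetramethyl-1,3,2-dioxaborolan-2-yl)benzene-1,3-diol, via O-borylated resorcinol 2 (not isolated), via triborylated arene 3 (not isolated)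
Conditions: HBpin (2.1 equiv), THF, rt; then [Ir(OMe)(cod)]2 (1.5 mol %), dtbpy (3 mol %), B2pin2 (1.0 equiv), 80 °C; MeOH quench
Reagents that add atoms: bis(pinacolato)diboron, CC1(C)OB(OC1(C)C)B1OC(C)(C)C(C)(C)O1; pinacolborane, [H]B1OC(C)(C)C(C)(C)O1 (atoms stay only in 2 and 3)
Why: Sterically governed iridium-catalysed aromatic C–H borylation of the in situ O-Bpin-masked diol hits C5, the only C–H without an ortho substituent, and methanol then strips the O–B masks.

**Step 2**
Reactants: 4 5-(pinacolatoboryl)benzene-1,3-diol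
Product: 6 3,5-bis(benzyloxy)phenol, via dibenzyl ether boronate 5 (not isolated)
Conditions: BnBr (2.2 equiv), K2CO3 (2.5 equiv), DMF, 40 °C; then 30 % aq H2O2, THF, 0 °C to rt
Reagents that add atoms: benzyl bromide, BrCc1ccccc1; hydrogen peroxide, OO
Why: Williamson etherification followed by boronate oxidation in the same pot differentiates the third ring A oxygen as the only free phenol.

**Step 3**
Reactants: 6 3,5-bis(benzyloxy)phenol; 7 formaldehyde
Product: 8 3,5-bis(benzyloxy)-2-[(dimethylamino)methyl]phenol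
Conditions: 37 % aq CH2O (1.0 equiv), 40 % aq Me2NH (1.05 equiv), EtOH, rt
Reagents that add atoms: dimethylamine, CNC
Why: The phenolic Mannich reaction is ortho-selective (hydrogen-bonded iminium delivery, and the para site is flanked by two OBn groups) and installs the future C4.

**Step 4**
Reactants: 9 catechol; 10 glyoxylic acid
Product: 11 rac-3,4-dihydroxymandelic acid
Conditions: 50 % aq 10 (1.0 equiv), NaOH (3 equiv), H2O, N2, 20 °C; HCl to pH 2
Reagents that add atoms: none
Why: Base-mediated hydroxyalkylation of the catecholate by glyoxylate (the mandelic acid step of the vanillin-type process) goes para to a phenoxide and gives the racemic acid, whose carbinol centre is erased later.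

**Step 5**
Reactants: 11 rac-3,4-dihydroxymandelic acid
Product: 12 rac-benzyl 2-[3,4-bis(benzyloxy)phenyl]-2-hydroxyacetate
Conditions: BnBr (3.3 equiv), K2CO3 (3.5 equiv), DMF, N2, 40 °C
Reagents that add atoms: benzyl bromide, BrCc1ccccc1
Why: Williamson and carboxylate alkylation under K2CO3 benzylates both phenols and the acid while the far less acidic secondary alcohol stays free.

**Step 6**
Reactants: 8 Mannich base; 12 benzyl mandelate
Product: 16 rac-benzyl 2-[3,4-bis(benzyloxy)phenyl]-3-[2,4-bis(benzyloxy)-6-hydroxyphenyl]-2-hydroxypropanoate, via dilithium enediolate 13 (not isolated), via ammonium iodide 14 (not isolated), via o-quinone methide 15 (not isolated)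
Conditions: 8, MeI (1.1 equiv), Et2O, rt (crude 14); 12, LiN(iPr)2 (3.2 equiv), THF, −78 °C; add 14, −78 to 0 °C; AcOH quench
Reagents that add atoms: methyl iodide, CI (atoms stay only in 14); LiN(iPr)2, [Li+].CC(C)[N-]C(C)C (Li stays only in 13)
Why: The phenoxide of 14 expels NMe3 to give o-quinone methide 15. Enediolate 13 traps 15 by Michael-type 1,4-addition driven by rearomatisation, which forms C3–C4; the new quaternary carbinol is racemic, which is harmless because it becomes the ketone carbon.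

**Step 7**
Reactants: 16 hydroxy ester
Product: 18 rac-5,7-bis(benzyloxy)-3-[3,4-bis(benzyloxy)phenyl]chromane-2,3-diol, via hydroxy aldehyde 17 (not isolated)
Conditions: iBu2AlH (3.3 equiv), CH2Cl2, −78 °C; aq KNaC4H4O6
Reagents that add atoms: none
Why: In this partial ester reduction the tetrahedral aluminate is held by the neighbouring alkoxide chelate, and on work-up aldehyde 17 is captured by the ortho phenol (hemiacetalisation), which closes ring C.

**Step 8 (key step)**
Reactants: 18 lactol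
Product: 20 rac-5,7-bis(benzyloxy)-2-[3,4-bis(benzyloxy)phenyl]chroman-3-one, via anomeric mesylate 19 (not isolated)
Conditions: MsCl (1.5 equiv), Et3N (4 equiv), CH2Cl2, −40 to 0 °C
Reagents that add atoms: methanesulfonyl chloride, CS(=O)(=O)Cl (atoms stay only in 19)
Why: Proposed new method: MsCl/Et3N sulfonylates the hemiacetal OH (the reagent pair that normally dehydrates 2-hydroxychromans), but C3 carries no hydrogen, so the axial mesylate 19 ionises with help from the O1 lone pair and the anti-periplanar, electron-rich 3,4-dibenzyloxyphenyl group, which bridges as a phenonium ion and moves from C3 to C2 while the tertiary OH, deprotonated by Et3N, collapses to the C3 ketone; this turns the isoflavan skeleton into the flavan skeleton and makes the C2–aryl bond, the ring C3–C4 bond lies near the oxocarbenium plane and cannot compete, and the base-buffered medium keeps the tertiary benzylic C3–OH from ionising; the closest known reaction types are the semipinacol (Tsuchihashi–Suzuki) rearrangement and the acyloin rearrangement of alpha-hydroxy aldehydes, neither of which has been shown on chromane-2,3-diols.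

**Step 9**
Reactants: 20 rac-flavan-3-one
Product: 21 (2R,3R)-5,7,3',4'-tetra-O-benzylepicatechin
Conditions: RuCl2[(R)-Xyl-SDP][(S,S)-DPEN] (0.5 mol %), KOtBu (10 mol %), iPrOH–toluene 2:1, H2 (50 atm), 25 °C; recrystallise
Reagents that add atoms: none
Why: Proposed new method: C2–H of 20 is alpha-keto, benzylic and alpha-aryloxy, so catalytic KOtBu racemises 20 quickly through the enolate while the Noyori-type ruthenium dihydride (diphosphine/diamine) reduces only the (2R)-ketone, delivering hydride anti to the C2 aryl group, which sets C2 (R) and C3 (R) together as the 2,3-cis alcohol; the closest known reaction type is the dynamic kinetic resolution hydrogenation of 2-aryl- and 2-alkoxycyclohexanones to cis alcohols (the catalyst antipode is chosen as the one that gives (1R,2R)-cis-2-substituted cyclohexanols), and this has not been shown on flavan-3-ones.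

**Step 10**
Reactants: 21 tetra-O-benzylepicatechin
Product: 22 (2R,3R)-8-bromo-5,7,3',4'-tetra-O-benzylepicatechin
Conditions: NBS (1.0 equiv), CH2Cl2, −78 °C to rt
Reagents that add atoms: N-bromosuccinimide, O=C1CCC(=O)N1Br
Why: Electrophilic aromatic bromination takes C8, the most nucleophilic and less shielded ring A position of benzylated flavan-3-ols.

**Step 11**
Reactants: 22 8-bromo monomer
Product: 23 (2R,3R,4S)-8-bromo-5,7,3',4'-tetra-O-benzyl-4β-(2-hydroxyethoxy)epicatechin
Conditions: DDQ (2 equiv), HOCH2CH2OH (10 equiv), CH2Cl2, rt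
Reagents that add atoms: ethylene glycol, OCCO
Why: DDQ benzylic oxidation (hydride abstraction) gives the ring A-stabilised C4 cation, and the glycol adds from the β face, trans to the axial 3-OH.

**Step 12**
Reactants: 23 capped electrophile; 21 tetra-O-benzylepicatechin (3 equiv, excess recovered)
Product: 24 [8-bromo-5,7,3',4'-tetra-O-benzylepicatechin]-(4β→8)-[5,7,3',4'-tetra-O-benzylepicatechin]
Conditions: TiCl4 (2 equiv), CH2Cl2–THF 9:1, 0 °C; H2O
Reagents that add atoms: none
Why: This is a Lewis acid-mediated Friedel–Crafts alkylation in which the flavan-4-yl cation (unable to self-condense at its brominated C8) is attacked by C8 of 21 on the β face, which sets C4 of the top unit 3,4-trans.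

**Step 13**
Reactants: 24 dimer
Product: 25 [8-bromo-5,7,3',4'-tetra-O-benzylepicatechin]-(4β→8)-[5,7,3',4'-tetra-O-benzyl-4β-(2-hydroxyethoxy)epicatechin]
Conditions: DDQ (2 equiv), HOCH2CH2OH (10 equiv), CH2Cl2, rt
Reagents that add atoms: ethylene glycol, OCCO
Why: The same DDQ benzylic oxidation takes the only remaining ring A benzylic CH2 (C4 of the lower unit), because the tertiary C4–H of the upper unit is buried and its cation cannot become planar.

**Step 14**
Reactants: 25 dimeric electrophile; 22 8-bromo monomer (5 equiv, excess recovered)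
Product: 26 [8-bromo-tetra-O-benzylepicatechin]-(4β→8)-[tetra-O-benzylepicatechin]-(4β→6)-[8-bromo-tetra-O-benzylepicatechin]
Conditions: TiCl4 (2 equiv), CH2Cl2–THF 9:1, 0 °C; H2O
Reagents that add atoms: none
Why: This is a Friedel–Crafts alkylation under halogen capping, in which C6 is the only free ring A position of 22, so the bond must be 4→6, and β-face attack sets C4 of the middle unit 3,4-trans.

**Step 15**
Reactants: 26 protected trimer
Product: 27 epicatechin-(4β→8)-epicatechin-(4β→6)-epicatechin (target)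
Conditions: H2 (1 atm), Pd(OH)2/C, NaOAc (2.2 equiv), THF–MeOH–H2O, rt
Reagents that add atoms: none
Why: Catalytic hydrogenolysis cleaves the twelve benzyl ethers and both aryl bromides in one operation, the acetate buffer takes up HBr so the acid-labile interflavan bonds survive, and no stereocentre is touched.

## Compound list
1 | resorcinol | Oc1cccc(O)c1 | starting material
2 | 1,3-bis[(4,4,5,5-tetramethyl-1,3,2-dioxaborolan-2-yl)oxy]benzene | CC1(C)OB(Oc2cccc(OB3OC(C)(C)C(C)(C)O3)c2)OC1(C)C | intermediate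
3 | 5-(pinacolatoboryl)-1,3-bis[(pinacolatoboryl)oxy]benzene | CC1(C)OB(Oc2cc(OB3OC(C)(C)C(C)(C)O3)cc(B3OC(C)(C)C(C)(C)O3)c2)OC1(C)C | intermediate
4 | 5-(4,4,5,5-tetramethyl-1,3,2-dioxaborolan-2-yl)benzene-1,3-diol | CC1(C)OB(c2cc(O)cc(O)c2)OC1(C)C | intermediate
5 | 2-[3,5-bis(benzyloxy)phenyl]-4,4,5,5-tetramethyl-1,3,2-dioxaborolane | CC1(C)OB(c2cc(OCc3ccccc3)cc(OCc3ccccc3)c2)OC1(C)C | intermediate
6 | 3,5-bis(benzyloxy)phenol | Oc1cc(OCc2ccccc2)cc(OCc2ccccc2)c1 | intermediate
7 | formaldehyde | C=O | starting material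
8 | 3,5-bis(benzyloxy)-2-[(dimethylamino)methyl]phenol | CN(C)Cc1c(O)cc(OCc2ccccc2)cc1OCc1ccccc1 | intermediate
9 | catechol | Oc1ccccc1O | starting material
10 | glyoxylic acid | O=CC(=O)O | starting material
11 | rac-3,4-dihydroxymandelic acid | OC(C(=O)O)c1ccc(O)c(O)c1 | intermediate
12 | rac-benzyl 2-[3,4-bis(benzyloxy)phenyl]-2-hydroxyacetate | OC(C(=O)OCc1ccccc1)c1ccc(OCc2ccccc2)c(OCc2ccccc2)c1 | intermediate
13 | dilithium enediolate of 12 | [Li+].[Li+].[O-]C(OCc1ccccc1)=C([O-])c1ccc(OCc2ccccc2)c(OCc2ccccc2)c1 | intermediate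
14 | [2,4-bis(benzyloxy)-6-hydroxybenzyl]trimethylammonium iodide | C[N+](C)(C)Cc1c(O)cc(OCc2ccccc2)cc1OCc1ccccc1.[I-] | intermediate
15 | 3,5-bis(benzyloxy)-6-methylidenecyclohexa-2,4-dien-1-one | C=C1C(=O)C=C(OCc2ccccc2)C=C1OCc1ccccc1 | intermediate
16 | rac-benzyl 2-[3,4-bis(benzyloxy)phenyl]-3-[2,4-bis(benzyloxy)-6-hydroxyphenyl]-2-hydroxypropanoate | OC(Cc1c(O)cc(OCc2ccccc2)cc1OCc1ccccc1)(C(=O)OCc1ccccc1)c1ccc(OCc2ccccc2)c(OCc2ccccc2)c1 | intermediate
17 | rac-2-[3,4-bis(benzyloxy)phenyl]-3-[2,4-bis(benzyloxy)-6-hydroxyphenyl]-2-hydroxypropanal | O=CC(O)(Cc1c(O)cc(OCc2ccccc2)cc1OCc1ccccc1)c1ccc(OCc2ccccc2)c(OCc2ccccc2)c1 | intermediate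
18 | rac-5,7-bis(benzyloxy)-3-[3,4-bis(benzyloxy)phenyl]chromane-2,3-diol (anomer mixture) | OC1Oc2cc(OCc3ccccc3)cc(OCc3ccccc3)c2CC1(O)c1ccc(OCc2ccccc2)c(OCc2ccccc2)c1 | intermediate
19 | 2-O-methanesulfonate of 18 | CS(=O)(=O)OC1Oc2cc(OCc3ccccc3)cc(OCc3ccccc3)c2CC1(O)c1ccc(OCc2ccccc2)c(OCc2ccccc2)c1 | intermediate
20 | rac-5,7-bis(benzyloxy)-2-[3,4-bis(benzyloxy)phenyl]chroman-3-one | O=C1Cc2c(OCc3ccccc3)cc(OCc3ccccc3)cc2OC1c1ccc(OCc2ccccc2)c(OCc2ccccc2)c1 | intermediate
21 | (2R,3R)-5,7,3',4'-tetra-O-benzylepicatechin | c1(OCc9ccccc9)cc(OCc9ccccc9)c2c(c1)O[C@H](c8ccc(OCc9ccccc9)c(OCc9ccccc9)c8)[C@H](O)C2 | intermediate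
22 | (2R,3R)-8-bromo-5,7,3',4'-tetra-O-benzylepicatechin | c1(OCc9ccccc9)cc(OCc9ccccc9)c2c(c1Br)O[C@H](c8ccc(OCc9ccccc9)c(OCc9ccccc9)c8)[C@H](O)C2 | intermediate
23 | (2R,3R,4S)-8-bromo-5,7,3',4'-tetra-O-benzyl-4β-(2-hydroxyethoxy)epicatechin | c1(OCc9ccccc9)cc(OCc9ccccc9)c2c(c1Br)O[C@H](c8ccc(OCc9ccccc9)c(OCc9ccccc9)c8)[C@H](O)[C@H]2OCCO | intermediate
24 | [8-bromo-tetra-O-benzylepicatechin]-(4β→8)-[tetra-O-benzylepicatechin] | c1(OCc9ccccc9)cc(OCc9ccccc9)c2c(c1Br)O[C@H](c8ccc(OCc9ccccc9)c(OCc9ccccc9)c8)[C@H](O)[C@H]2c1c(OCc9ccccc9)cc(OCc9ccccc9)c2c1O[C@H](c8ccc(OCc9ccccc9)c(OCc9ccccc9)c8)[C@H](O)C2 | intermediate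
25 | [8-bromo-tetra-O-benzylepicatechin]-(4β→8)-[tetra-O-benzyl-4β-(2-hydroxyethoxy)epicatechin] | c1(OCc9ccccc9)cc(OCc9ccccc9)c2c(c1Br)O[C@H](c8ccc(OCc9ccccc9)c(OCc9ccccc9)c8)[C@H](O)[C@H]2c1c(OCc9ccccc9)cc(OCc9ccccc9)c2c1O[C@H](c8ccc(OCc9ccccc9)c(OCc9ccccc9)c8)[C@H](O)[C@H]2OCCO | intermediate
26 | [8-bromo-tetra-O-benzylepicatechin]-(4β→8)-[tetra-O-benzylepicatechin]-(4β→6)-[8-bromo-tetra-O-benzylepicatechin] | c1(OCc9ccccc9)cc(OCc9ccccc9)c2c(c1Br)O[C@H](c8ccc(OCc9ccccc9)c(OCc9ccccc9)c8)[C@H](O)[C@H]2c1c(OCc9ccccc9)cc(OCc9ccccc9)c2c1O[C@H](c8ccc(OCc9ccccc9)c(OCc9ccccc9)c8)[C@H](O)[C@H]2c1c(OCc9ccccc9)c(Br)c2c(c1OCc9ccccc9)C[C@@H](O)[C@@H](c8ccc(OCc9ccccc9)c(OCc9ccccc9)c8)O2 | intermediate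
27 | epicatechin-(4β→8)-epicatechin-(4β→6)-epicatechin | Oc1cc(O)c2c(c1)O[C@H](c1ccc(O)c(O)c1)[C@H](O)[C@H]2c1c(O)cc(O)c2c1O[C@H](c1ccc(O)c(O)c1)[C@H](O)[C@H]2c1c(O)cc2c(c1O)C[C@@H](O)[C@@H](c1ccc(O)c(O)c1)O2 | target

## Step count and risks
Total steps: 15. Longest linear sequence: 13 (1→4→6→8→16→18→20→21→22→23→24→25→26→27).

**Step 8 (new 1,2-aryl shift).**
- Failure modes: the tertiary OH may close a 2,3-epoxide, after which C3 ionises and a hydride shift gives the 3-aryl-dihydrocoumarin. Alternatively, the phenol of the open-chain form may be sulfonylated.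
- The fallback sets out from 6 and 12, comes back at 20, and uses no skeletal shift.
- Mitsunobu etherification (PPh3, DIAD, THF) of phenol 6 by hydroxy ester 12 gives rac-benzyl 2-[3,5-bis(benzyloxy)phenoxy]-2-[3,4-bis(benzyloxy)phenyl]acetate F1, which already holds the O1–C2 bond.
- Acylation of dimethylsulfoxonium methylide (Me3S(O)I, KOtBu, THF, 60 °C) by F1 gives the beta-keto sulfoxonium ylide F2.
- [Ir(cod)Cl]2-catalysed carbene transfer onto the arene ortho to O1 closes C4–C4a and gives 20. This is the sulfoxonium version of the diazoketone route to chroman-3-ones.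

**Step 9 (new dynamic kinetic resolution).**
- Failure modes: low enantioselection on a ketone flanked by two benzylic-type carbons, or base-induced decay of 20.
- The fallback sets out from 20 and comes back at 21.
- LiBH(sBu)3 in THF at −78 °C, the established cis-selective reduction of this ketone, gives rac-5,7,3',4'-tetra-O-benzylepicatechin F3.
- Preparative chiral HPLC on a cellulose carbamate phase delivers 21.
- The unwanted (2S,3S)-tetra-O-benzylepicatechin F4 is returned to 20 by Dess–Martin oxidation.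

**Step 13 (C4 oxidation of a dimer).**
- Failure modes: attack at the upper-unit C4–H or at C2–H, or low conversion.
- The fallback sets out from 21 (and uses 23 and 22), comes back at 26, and replaces late oxidation by orthogonal leaving groups.
- DDQ and ethylene glycol on 21 give 5,7,3',4'-tetra-O-benzyl-4β-(2-hydroxyethoxy)epicatechin F5.
- Thiolysis of F5 with 2,6-dimethylbenzenethiol and BF3·OEt2 (CH2Cl2, −78 °C) gives 5,7,3',4'-tetra-O-benzyl-4β-(2,6-dimethylphenylthio)epicatechin F6.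
- The hard Lewis acid BF3·OEt2 activates only the O-leaving group of 23, so C8 of F6 attacks it and gives the dimeric 4β-thioether F7.
- The thiophile AgBF4 then ionises F7 in the presence of 22 (5 equiv) to give 26.

## Further compounds
F1 | step 8 | rac-benzyl 2-[3,5-bis(benzyloxy)phenoxy]-2-[3,4-bis(benzyloxy)phenyl]acetate | O=C(OCc1ccccc1)C(Oc1cc(OCc2ccccc2)cc(OCc2ccccc2)c1)c1ccc(OCc2ccccc2)c(OCc2ccccc2)c1
F2 | step 8 | rac-1-(dimethyloxosulfaniumyl-ylide)-3-[3,5-bis(benzyloxy)phenoxy]-3-[3,4-bis(benzyloxy)phenyl]propan-2-one | CS(C)(=O)=CC(=O)C(Oc1cc(OCc2ccccc2)cc(OCc2ccccc2)c1)c1ccc(OCc2ccccc2)c(OCc2ccccc2)c1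
F3 | step 9 | rac-5,7,3',4'-tetra-O-benzylepicatechin (1:1 pair of cis enantiomers) | c1(OCc9ccccc9)cc(OCc9ccccc9)c2c(c1)O[C@H](c8ccc(OCc9ccccc9)c(OCc9ccccc9)c8)[C@H](O)C2.c1(OCc9ccccc9)cc(OCc9ccccc9)c2c(c1)O[C@@H](c8ccc(OCc9ccccc9)c(OCc9ccccc9)c8)[C@@H](O)C2
F4 | step 9 | (2S,3S)-5,7,3',4'-tetra-O-benzylepicatechin | c1(OCc9ccccc9)cc(OCc9ccccc9)c2c(c1)O[C@@H](c8ccc(OCc9ccccc9)c(OCc9ccccc9)c8)[C@@H](O)C2
F5 | step 13 | 5,7,3',4'-tetra-O-benzyl-4β-(2-hydroxyethoxy)epicatechin | c1(OCc9ccccc9)cc(OCc9ccccc9)c2c(c1)O[C@H](c8ccc(OCc9ccccc9)c(OCc9ccccc9)c8)[C@H](O)[C@H]2OCCO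
F6 | step 13 | 5,7,3',4'-tetra-O-benzyl-4β-(2,6-dimethylphenylthio)epicatechin | c1(OCc9ccccc9)cc(OCc9ccccc9)c2c(c1)O[C@H](c8ccc(OCc9ccccc9)c(OCc9ccccc9)c8)[C@H](O)[C@H]2Sc1c(C)cccc1C
F7 | step 13 | [8-bromo-tetra-O-benzylepicatechin]-(4β→8)-[tetra-O-benzyl-4β-(2,6-dimethylphenylthio)epicatechin] | c1(OCc9ccccc9)cc(OCc9ccccc9)c2c(c1Br)O[C@H](c8ccc(OCc9ccccc9)c(OCc9ccccc9)c8)[C@H](O)[C@H]2c1c(OCc9ccccc9)cc(OCc9ccccc9)c2c1O[C@H](c8ccc(OCc9ccccc9)c(OCc9ccccc9)c8)[C@H](O)[C@H]2Sc1c(C)cccc1C
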